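The earlier runs and the new flask come from a simulation with constants of no real substance, and the scatter is random.

A small charge of free catalyst, 0.14 mol% of the substrate, asks each catalyst in the flask for 714 turnovers before the substrate is finished.

| flask | substrate | gas phase | free catalyst | remark | time |
|---|---|---|---|---|---|
| gamma | 26 mM | 1.3 mM (held) | 0.14 mol% | run made earlier |  |
| flask | 13 mM | 1.3 mM (held) | 0.14 mol% |  | 30 min |

gamma run (percent of the substrate charged): time / min: product / % = 0.833: 2.1; 2.50: 8.9; 4.00: 13.3; 6.00: 20.0; 10.0: 32.3

(readings scatter by 0.5 percentage points)

* product at 30 min, in percent of the substrate charged
* concentration of dissolved gas in solution at 30 min, in percent of saturation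

- at the start none of the gas phase is in solution
- no earlier run changes the charge of free catalyst; that part of a forecast is a guess

Product in the gamma run climbs in a nearly straight line, and its last reading, 32.3% at 10.0 min, gives an average of 23.1 min⁻¹ per catalyst, read as the turnover frequency, while a third of the gamma substrate goes. Held for 30 min in the flask, that frequency offers 692 turnovers, which gives 0.969 for the turnover ratio, turnovers on offer per turnover the charge asks for. Loading, frequency and time are folded into this one number, and a value near one means the straight line meets the end of the substrate close to the asked time. One number is not enough, though: carrying the frequency over to the flask, with half the substrate at the same loading, is a guess, and the gamma readings end at 32.3% product, short of the last stretch of substrate. This reckoning therefore commits the flask to product a little under 96.9%.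

The forecast, which reads gamma as “first order in substrate”, gives 50% product and 96% of saturation.

The flask gives 86.4% product, with dissolved gas at 89.7% of saturation.

    gas phase ⇌ dissolved gas, rate k1*(csat - [dissolved gas]) (kL = 0.750 min⁻¹)
    substrate + dissolved gas + free catalyst → free catalyst + product (k = 1.40 × 10⁵ M⁻² s⁻¹)
    free catalyst + product → spent catalyst (k = 5.90 M⁻¹ min⁻¹)

Each catalyst charged to the flask has averaged 617 turnovers of the 692 counted, and by 30.0 min free catalyst is down to 27.8%, with spent catalyst at 72.2%. The same flask read at 50 min has 1.61 as its turnover ratio, well past one, so the count has the substrate finished. That neighbour nevertheless holds 92.2% product and 7.62% substrate, with free catalyst at 6.97%.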